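(The data come from a simulation with made-up constants, and the scatter is random.)

When two partners compete for one fleeting form of G, each at a rate proportional to its own amount, the logarithms of their fractions left keep a fixed proportion as the flask runs. We carry that proportion.

common to all: G 20 mM
- north-west: Q 0.90 equiv; L 1.2 equiv; the very flask that is asked about, followed so far
- north: Q 0.90 equiv; L 2.4 equiv; run made earlier
- flask: Q 0.900 equiv; L 1.20 equiv; time 4.0 h

north-west run (percent of the G charged)

| time / min | J / % | X / % |
|---|---|---|
| 10.0 | 53 | 32 |
| 15.0 | 51 | 31 |
| 25.0 | 49 | 30 |
| 40.0 | 48 | 30 |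
| 80.0 | 46 | 29 |
| 120 | 52 | 30 |

north run (percent of the G charged)

| time / h | J / % | X / % |
|---|---|---|
| 0.667 | 64 | 23 |
| 1.33 | 67 | 20 |
| 2.00 | 64 | 23 |
| 2.50 | 67 | 18 |
| 3.00 | 66 | 17 |
| 4.00 | 66 | 21 |

(each reading ± 2 percentage points)

* ratio of J to X at 6.0 s
* ratio of J to X at 4.0 h
* which of J and X there is more of at 4.0 h



The north-west flask looks contradictory. From the first reading it stands still, with J near 49.8% and X near 30.3%. Yet if each J took one L and each X one Q, that flask still holds 58.5% of its L and 66.3% of its Q. With that much of both partners present, we take G, the limiting reagent, as what stopped it.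

The north flask, with J near 65.7% and X near 20.3%, shows a different ratio of J to X, yet the proportion read from it comes out close. North-west gives 1.31 and north gives 1.25. We keep their mean, 1.28, as s, the selectivity factor: the logarithm of the fraction of L left over that of the fraction of Q left.

While both fractions stand near whole, the ratio of J to X comes close to s times the charge of L over the charge of Q; taking them as near whole at 6.0 s, we reckon 1.70 for that time. The flat north-west readings end at 120 min, and carrying their mean ratio forward we expect 1.64 at 4.0 h.

The forecast says 1.9 at 6.0 s and 1.65 at 4.0 h, with J ahead (“Partitioning fits slightly better”), and its early figure stands above ours.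

The flask gives 1.69 at 6.0 s and 1.63 at 4.0 h, with J ahead at 50.1% against 30.8%.

    G → D (k = 5.12 /min)
    Q + D → X (k = 12300 /M/min)
    L + D → J (k = 15900 /M/min)
    D → Z (k = 78.3 /min)
    2 G → E (k = 16.0 /M/min)

At 4.00 h the flask holds G at 0%, with 65.8% of Q and 58.2% of L left, and leaving out the step to Z makes no difference to the ratio at that time. Those two fractions give s as 1.29. For the neighbour charged with 2.20 equiv of Q, our s gives a ratio of 0.696 with both fractions taken as near whole at 6.0 s, and at that time that flask shows 0.695.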